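A factor of 0.550 is what I plan with: the reach per equivalent of partner in the grey run at 57 °C, over that in the blue run at 35 °C.

| flask | left-handed substrate | right-handed substrate | partner | free catalyst | temperature | remark | time |
|---|---|---|---|---|---|---|---|
| blue | 30 mM | 30 mM | 1.2 equiv | 1.2 mol% | 35 °C | run made earlier |  |
| grey | 30 mM | 30 mM | 5.9 equiv | 1.2 mol% | 57 °C | run made earlier |  |
| oak | 30 mM | 30 mM | 4.00 equiv | 1.2 mol% | 25 °C |  | 8.0 h |
| ash | 30 mM | 30 mM | 1.00 equiv | 1.2 mol% | 65 °C |  | 8.0 h |
| larch | 30 mM | 30 mM | 1.00 equiv | 1.2 mol% | 25 °C |  | 8.0 h |
| cedar | 30 mM | 30 mM | 4.00 equiv | 1.2 mol% | 65 °C |  | 8.0 h |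

| blue: time / h | blue: left-handed product / % | grey: time / min | grey: left-handed product / % |
|---|---|---|---|
| 0.200 | 14.1 | 2.50 | 33.2 |
| 0.333 | 18.7 | 8.00 | 49.3 |
| 0.417 | 19.9 | 12.0 | 53.5 |
| 0.667 | 23.7 | 20.0 | 57.7 |
| 1.00 | 27.1 | 30.0 | 59.5 |
| 1.50 | 29.5 | 40.0 | 61.3 |
| 2.50 | 32.1 | 50.0 | 62.1 |

(each reading ± 0.3 percentage points)

- ranking by amount of left-handed product, in percent of the left-handed substrate and right-handed substrate together charged, from high to low, at 8.0 h (oak / ash / larch / cedar)
- the same order at 25 min (oak / ash / larch / cedar)
- the amount of left-handed product, in percent of the left-handed substrate and right-handed substrate together charged of the flask you put first, at 8.0 h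
- the amount of left-handed product, in percent of the left-handed substrate and right-handed substrate together charged of the flask you put last, at 8.0 h

I count the fraction of left-handed substrate left, not the product made, and call minus its logarithm the reach; at constant catalyst and partner, and with no right-handed substrate turning into left-handed substrate, the reach grows linearly with time (pseudo-first-order). Two times make it. The use time is the first reading's time over the reach at that reading: 0.604 h in blue, 2.29 min in grey. The working life is the time the first mean rate would need to make the last reading's product: 0.455 h in blue, 4.68 min in grey. Life over use time gives reaches of 0.754 and 2.04, and dividing each by its equivalents gives the factor, a reading with the scatter of these readings and with temperature and partner confounded.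

If I put the whole factor down to temperature and the fall per degree stays the same, ash has 0.337 of larch's reach, so I put larch above ash at 8.0 h. At 25 min I put ash ahead, because the use time multiplied by the equivalents is shorter in grey, the hotter run, than in blue. I put oak and cedar, with 4.00 equiv, above both, and cedar first as a judgement, since grey's 62.1 % passes what the left-handed substrate charged could give by itself.

The forecast says cedar > oak > ash > larch at 8.0 h and cedar > oak > ash > larch at 25 min, with 59 % and 26 %, on the ground that “Final yield then depends mainly on partner”.

The flask gives cedar > oak > larch > ash at 8.0 h, with 63.0 % and 26.5 %, and cedar > oak > ash > larch at 25 min.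

    left-handed substrate ⇌ right-handed substrate (k = 0.00386 min⁻¹, Ea = 84.0 kJ mol⁻¹)
    partner + free catalyst + left-handed substrate → free catalyst + left-handed product (k = 1940 M⁻² min⁻¹, Ea = 40.0 kJ mol⁻¹)
    2 free catalyst → spent catalyst (k = 29.1 M⁻¹ min⁻¹, Ea = 59.0 kJ mol⁻¹)
    partner → decomposition product (k = 4.17 × 10⁻⁵ min⁻¹, Ea = 107 kJ mol⁻¹)
    partner + free catalyst + right-handed substrate → free catalyst + right-handed product (k = 691 M⁻² min⁻¹, Ea = 41.0 kJ mol⁻¹)
    (constants at 25 °C)

At 8.0 h ash keeps 63 % of its left-handed substrate and larch 55 %, so ash has 0.761 of larch's reach against my 0.337: the order of the two stands, the size does not. The neighbour is cedar run at 80 °C. At 8.0 h cedar keeps 8.9 % of its left-handed substrate, and my factor for that step, 0.665, reckons 20.0 % kept. The neighbour keeps 20 % and holds 56.4 % left-handed product.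

The runs are simulated with constants of no real substance; noise was put on by code.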